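**Remark on the chemistry:** all polycarbonyl compounds are written as single enol tautomers (the target in the tautomer of the given SMILES), the tautomers interconvert freely, and 1 and 3 are taken to be commercially available.

## Structural features

Pentaalbaspidin BBBBB is an achiral, constitutionally symmetric chain of five six-membered carbocycles, rings A to E, joined by four CH2 bridges. Rings A and E are 2-butanoyl-3,5-dihydroxy-6,6-dimethylcyclohexa-2,4-dien-1-one (butyrylfilicinic acid) units bound through C4, their only enol C–H position. Rings B, C and D are hexasubstituted butyrylphloroglucinols with the butanoyl group on C1, hydroxyls on C2, C4 and C6, and bridges on C3 and C5. There is no stereocentre (the only sp3 ring atoms are the two CMe2 carbons), so no stereocentres stand next to each other and nothing stereochemical has to be set. The fragile groups are the bridges and the acyl groups: every CH2 lies between two rings with ortho oxygens, so it can leave either ring as an o-quinone methide (base, heat) or as a benzylic cation (acid), which exchanges rings between chains, and the β-triketone and o-acylphenol units are open to retro-Claisen cleavage and, as polyphenolates, to air oxidation. The real difficulty is control of sequence and chain length: the monomer of rings B, C and D has two equivalent nucleophilic carbons and the monomer of rings A and E has one, so direct methylene bridging gives statistical oligomer mixtures. The key step exploits the polyketide make-up of rings B and D: in each, C2 to C6 can be carried as C2 to C6 of a 4-hydroxy-2H-pyran-2-one and C1 as the CH2 of a 6-(2-oxopentyl) side chain, so that the ring bond C1–C2 is made last by a Claisen ring closure. In that pyranone only C3 (the future bridge carbon towards ring C) is a strong carbon nucleophile, while C5 (the future bridge carbon towards ring A or E) becomes nucleophilic only once the aromatic ring exists.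

## Logic of the disconnections

In one sentence: rings B and D are created together by a twofold pyranone-to-acylphloroglucinol Claisen recyclisation of 6, which delivers 8 with exactly one free carbon on each end ring.

**12 to 8 and two molecules of 10.** The two outer bridge bonds (CH2 to C5 of rings B and D) are cut. Rings A and E are chain ends with a single reactive carbon, so this cut removes both caps at once and leaves a symmetric three-ring core. The forward step (through 11) demands that 8 has exactly two free ring carbons and that 10 is an electrophile with no nucleophilic carbon of its own; both hold by constitution.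

**8 to 6 (key).** The ring bonds C1–C2 of rings B and D are cut (retro-Claisen) and the carboxyl carbon C2 is re-closed onto the C6 oxygen as a lactone, which turns both end rings into 4-hydroxy-2-pyranones. The reason is that an aromatic end ring would have needed two equivalent nucleophilic carbons to be told apart, whereas the pyranone offers one. The gain is that the three-ring chain of defined length descends from a precursor in which over-alkylation and chain growth are not possible. The forward step (through 7) must prefer Claisen over aldol closure and must leave the two existing bridges in place.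

**6 to 4 and two molecules of 2.** The two bridge bonds between CH2 and C3 of the pyranones are cut. This separates a ring C bis-electrophile that has no ring C–H from a nucleophile with a single reactive carbon, so the coupling (through 5) can only stop at the 1:2 adduct. The forward step demands C3 selectivity on 2 over its C5 and side-chain CH2.

**4 to 3.** The two C–CH2N bonds are cut. Twofold aminomethylation uses up both free ring carbons of 3, which is what makes 4 a pure electrophile. The demand is exhaustive substitution without premature loss of amine.

**2 to 1.** The bond between the side-chain CH2 and the ketone carbon is cut. This traces the pyranone back to the commercial triacetic acid lactone and a butanoyl donor. The demand is acylation at the 6-methyl carbon through the dianion.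

**10 to 9 to 3.** The C–CH2N bond and then the two C–CH3 bonds at C6 are cut. Ring A (and E) thus comes from the same commercial phenol as ring C. The demand is geminal C-methylation at one ring carbon, followed by aminomethylation at the only remaining enol C–H.

## Other disconnections considered

**Alternative 1:** (the route drawn first). Cut the two inner bridge bonds at rings B and D, then the outer ones: 12 from 4 and two molecules of the two-ring arm 2-butanoyl-4-[(3-butanoyl-2,4,6-trihydroxyphenyl)methyl]-3,5-dihydroxy-6,6-dimethylcyclohexa-2,4-dien-1-one A1, itself from 10 and 3. The forward key step is the twofold o-quinone-methide alkylation of A1 by 4. The chosen plan is preferred because A1 has to be made from 3, which has two equivalent nucleophilic carbons, and A1 keeps one of them; the electrophile from 10 therefore competes for 3 and for A1 with no structural bias, and only a large excess of 3 can limit this. The chosen route pairs, in every coupling, an electrophile without ring C–H with a nucleophile that has exactly the required number of reactive carbons. Alternative 1 is also the plan that does not change the problem.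

**Alternative 2:** Cut the four C–CH3 bonds of rings A and E. The precursor is the all-aromatic pentamer of five methylene-bridged butyrylphloroglucinol rings A2, and the forward key step is a fourfold C-methylation with NaOMe and MeI that dearomatises the two end rings. After the first methyl group has entered each end ring, the second must choose that C–CH3 carbon over eight ring carbons bearing CH2 bridges, which are enolate carbons of the same kind. Nothing in the structure secures that choice, the strongly basic medium is the one in which bridges exchange, and A2 needs the same chain-length control as the target, so no simplicity is gained.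

**Alternative 3:** Cut the five ring–C(=O) bonds. The precursor is the acyl-free pentamer A3 (two filicinic acid and three phloroglucinol rings), and the forward key step is a fivefold C-butanoylation (butanoic acid and BF3·OEt2, or Fries rearrangement of the perbutanoate). It is attractive because each ring has exactly one free carbon. However, the acyl groups are what limit the ring monomers to two and one nucleophilic carbons; without them phloroglucinol has three and filicinic acid two, so A3 is harder to assemble than the target. In addition, acyl-free diarylmethane links between such electron-rich rings are cleaved by the acid needed for acylation (retro-Friedel–Crafts exchange). The step would therefore leave the chain problem unsolved and add a new lability.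

Key step: step 4

## Route

Step 1
Reactants: 1 4-hydroxy-6-methyl-2H-pyran-2-one (triacetic acid lactone)
Product: 2 4-hydroxy-6-(2-oxopentyl)-2H-pyran-2-one
Conditions: LiN(i-Pr)2 (3.2 equiv), THF, −78 °C; methyl butanoate (1.1 equiv), −78 → 0 °C; aq. HCl
Reagents that add atoms: methyl butanoate, CCCC(=O)OC
Why: Claisen acylation of the O,C-dilithio dianion of 1, which reacts at the 6-methyl carbon (terminus of the vinylogous enolate); the third equivalent of base takes up the more acidic proton of the product so that the dianion is not quenched.

Step 2
Reactants: 3 1-(2,4,6-trihydroxyphenyl)butan-1-one (butyrylphloroglucinol)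
Product: 4 1-{3,5-bis[(dimethylamino)methyl]-2,4,6-trihydroxyphenyl}butan-1-one
Conditions: CH2(NMe2)2 (2.5 equiv), 1,4-dioxane, 0 → 20 °C; product collected as the zwitterion
Reagents that add atoms: N,N,N',N'-tetramethylmethanediamine, CN(C)CN(C)C
Why: Twofold phenolic Mannich reaction: the acidic phenol releases the iminium ion from the aminal, which substitutes both unsubstituted ring carbons; after two substitutions no ring C–H is left, so the reaction ends by itself and 4 can no longer act as a carbon nucleophile.

Step 3
Reactants: 4 1-{3,5-bis[(dimethylamino)methyl]-2,4,6-trihydroxyphenyl}butan-1-one; 2 4-hydroxy-6-(2-oxopentyl)-2H-pyran-2-one (2.2 equiv)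
Product: 6 1-{2,4,6-trihydroxy-3,5-bis{[4-hydroxy-2-oxo-6-(2-oxopentyl)-2H-pyran-3-yl]methyl}phenyl}butan-1-one (bis-pyranone), via mono(pyranonylmethyl) mono-Mannich base 5 (not isolated)
Conditions: 1,4-dioxane, 100 °C, slow N2 stream
Reagents that add atoms: none
Why: Elimination–addition of a phenolic Mannich base: each o-hydroxybenzylamine arm loses Me2NH on heating and the transient o-quinone methide is captured by C3 of 2, the carbon between lactone carbonyl and enol, as in the formation of methylenebis(4-hydroxypyranones). Since 4 has no ring C–H and 2 has one strongly nucleophilic carbon, the coupling can only end at the 1:2 adduct.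

Step 4
Reactants: 6 1-{2,4,6-trihydroxy-3,5-bis{[4-hydroxy-2-oxo-6-(2-oxopentyl)-2H-pyran-3-yl]methyl}phenyl}butan-1-one
Product: 8 1-{2,4,6-trihydroxy-3,5-bis[(3-butanoyl-2,4,6-trihydroxyphenyl)methyl]phenyl}butan-1-one (three-ring core), via bis(methyl 3,5,7-trioxodecanoate) 7 (not isolated)
Conditions: Mg(OMe)2 (12 equiv), MeOH, reflux, N2; then cold 1 M aq. HCl
Reagents that add atoms: none
Why: Methoxide opens each lactone at C2 to the magnesium-chelated methyl 3,5,7-trioxodecanoate arm of 7; in the chelate the C6 carbanion (the former side-chain CH2, flanked by the C5 and C7 carbonyls) attacks the ester carbon C1 and methoxide leaves, a Claisen (Dieckmann-type) condensation that returns the methanol taken up in the opening. Each of rings B and D closes in the 6-(enolexo)-exo-trig mode, and the cyclohexane-1,3,5-trione formed tautomerises at once to the aromatic magnesium phenolate, which makes the closure irreversible. The closest known reaction type is the Mg(OMe)2-mediated recyclisation of 6-(2-oxoalkyl)-4-hydroxy-2-pyranones and of 3,5,7-triketo esters to acylphloroglucinols, the laboratory copy of the polyketide Claisen cyclisation. No stereocentre is formed, and the undefined centre at C2 of each arm of 7 disappears on aromatisation. The step needs Claisen closure (C6 to C1) in preference to aldol closure: the aldol mode C2 to C7 that gives resorcylates from unsubstituted chains would make C2 quaternary here because C2 carries the benzylic CH2, so it cannot aromatise and stays reversible, C8 is only singly activated, and magnesium chelation of the polycarbonyl chain favours C-acylation. The step also needs the two existing bridges to stay in place; the magnesium phenolates of ring C, tied up by chelation to the ortho butanoyl group, are poor donors for retro-Michael loss of the bridge at 65 °C. The former pyranone C3 ends up between two hydroxyls carrying the bridge, and the former C5–H becomes the single free carbon of each new ring.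

Step 5
Reactants: 3 1-(2,4,6-trihydroxyphenyl)butan-1-one
Product: 9 2-butanoyl-3,5-dihydroxy-6,6-dimethylcyclohexa-2,4-dien-1-one (butyrylfilicinic acid)
Conditions: NaOMe (3 equiv), MeI (2.2 equiv), MeOH, 0 → 20 °C; aq. HCl
Reagents that add atoms: iodomethane, CI
Why: Dearomatising geminal C-methylation of the acylphloroglucinol polyanion, the established entry to acylfilicinic acids; the second methyl group enters the carbon that already carries the first because that enolate carbon is the more electron-rich one.

Step 6
Reactants: 9 2-butanoyl-3,5-dihydroxy-6,6-dimethylcyclohexa-2,4-dien-1-one
Product: 10 2-butanoyl-4-[(dimethylamino)methyl]-3,5-dihydroxy-6,6-dimethylcyclohexa-2,4-dien-1-one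
Conditions: CH2(NMe2)2 (1.2 equiv), CH2Cl2, 0 → 20 °C; inner salt filtered off
Reagents that add atoms: N,N,N',N'-tetramethylmethanediamine, CN(C)CN(C)C
Why: Mannich reaction at C4, the only unsubstituted enol carbon of the vinylogous acid; the product should separate as an ammonium enolate inner salt, which keeps it from losing amine at this temperature.

Step 7
Reactants: 8 1-{2,4,6-trihydroxy-3,5-bis[(3-butanoyl-2,4,6-trihydroxyphenyl)methyl]phenyl}butan-1-one; 10 2-butanoyl-4-[(dimethylamino)methyl]-3,5-dihydroxy-6,6-dimethylcyclohexa-2,4-dien-1-one (2.4 equiv)
Product: 12 pentaalbaspidin BBBBB, via singly capped tetramer 11 (not isolated)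
Conditions: 1,4-dioxane, 80 °C, slow N2 stream; then wash with dilute aq. HCl
Reagents that add atoms: none
Why: Elimination–addition of the Mannich base: 10 loses Me2NH to the 4-methylidene triketone (o-quinone methide type), which is captured by the single free aromatic carbon of each end ring of 8 in a Michael-type Friedel–Crafts alkylation. The electrophile has no nucleophilic carbon and the product has no ring C–H left, so the capping is self-terminating.

## Compound list

1 | 4-hydroxy-6-methyl-2H-pyran-2-one (triacetic acid lactone) | CC1=CC(O)=CC(=O)O1 | starting material
2 | 4-hydroxy-6-(2-oxopentyl)-2H-pyran-2-one | CCCC(=O)CC1=CC(O)=CC(=O)O1 | intermediate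
3 | 1-(2,4,6-trihydroxyphenyl)butan-1-one (butyrylphloroglucinol) | CCCC(=O)c1c(O)cc(O)cc1O | starting material
4 | 1-{3,5-bis[(dimethylamino)methyl]-2,4,6-trihydroxyphenyl}butan-1-one | CCCC(=O)c1c(O)c(CN(C)C)c(O)c(CN(C)C)c1O | intermediate
5 | 1-{3-[(dimethylamino)methyl]-2,4,6-trihydroxy-5-{[4-hydroxy-2-oxo-6-(2-oxopentyl)-2H-pyran-3-yl]methyl}phenyl}butan-1-one (not isolated) | CCCC(=O)c1c(O)c(CN(C)C)c(O)c(CC2=C(O)C=C(CC(=O)CCC)OC2=O)c1O | intermediate
6 | 1-{2,4,6-trihydroxy-3,5-bis{[4-hydroxy-2-oxo-6-(2-oxopentyl)-2H-pyran-3-yl]methyl}phenyl}butan-1-one | CCCC(=O)c1c(O)c(CC2=C(O)C=C(CC(=O)CCC)OC2=O)c(O)c(CC3=C(O)C=C(CC(=O)CCC)OC3=O)c1O | intermediate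
7 | dimethyl 2,2'-[(5-butanoyl-2,4,6-trihydroxy-1,3-phenylene)bis(methylene)]bis(3,5,7-trioxodecanoate), present as magnesium chelate, configuration at the two C2 atoms undefined (not isolated) | CCCC(=O)c1c(O)c(CC(C(=O)OC)C(=O)CC(=O)CC(=O)CCC)c(O)c(CC(C(=O)OC)C(=O)CC(=O)CC(=O)CCC)c1O | intermediate
8 | 1-{2,4,6-trihydroxy-3,5-bis[(3-butanoyl-2,4,6-trihydroxyphenyl)methyl]phenyl}butan-1-one | CCCC(=O)c1c(O)c(Cc2c(O)cc(O)c(C(=O)CCC)c2O)c(O)c(Cc3c(O)cc(O)c(C(=O)CCC)c3O)c1O | intermediate
9 | 2-butanoyl-3,5-dihydroxy-6,6-dimethylcyclohexa-2,4-dien-1-one (butyrylfilicinic acid) | CCCC(=O)C1=C(O)C=C(O)C(C)(C)C1=O | intermediate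
10 | 2-butanoyl-4-[(dimethylamino)methyl]-3,5-dihydroxy-6,6-dimethylcyclohexa-2,4-dien-1-one | CCCC(=O)C1=C(O)C(CN(C)C)=C(O)C(C)(C)C1=O | intermediate
11 | singly capped tetramer: 8 in which one end ring carries at its free carbon the (5-butanoyl-2,6-dihydroxy-3,3-dimethyl-4-oxocyclohexa-1,5-dien-1-yl)methyl group (not isolated) | CCCC(=O)C1=C(O)C(Cc2c(O)c(Cc3c(O)c(Cc4c(O)cc(O)c(C(=O)CCC)c4O)c(O)c(C(=O)CCC)c3O)c(O)c(C(=O)CCC)c2O)=C(O)C(C)(C)C1=O | intermediate
12 | pentaalbaspidin BBBBB | CCCC(=O)C1=C(O)C(Cc2c(O)c(Cc3c(O)c(Cc4c(O)c(CC5=C(O)C(C)(C)C(=O)C(C(=O)CCC)=C5O)c(O)c(C(=O)CCC)c4O)c(O)c(C(=O)CCC)c3O)c(O)c(C(=O)CCC)c2O)=C(O)C(C)(C)C1=O | target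

## Step count and risks

Total step count: 7. Longest linear sequence: 4 steps (1 → 2 → 6 → 8 → 12, steps 1, 3, 4 and 7; the branch 3 → 4 → 6 → 8 → 12 is equally long).

**Step 4 (key step).** The most likely failure is exchange of the methylene bridges: a ring C phenolate can expel the neighbouring stabilised carbanion by retro-Michael fragmentation, and recombination then scrambles chain length. The second concern is incomplete twofold conversion, with one arm going back to the lactone or closing by an aldol path. Both arise because the medium is basic and hot while the bridges already exist. Fallback: from 4, thermolysis in 1,4-dioxane with a large excess (at least tenfold) of 3, so that statistics confine each molecule of 3 to one alkylation and the excess is recovered. This classical o-quinone-methide alkylation rejoins the route at 8 and makes no compound outside the compound list (F0).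

**Step 3.** The most likely failure is loss of site selectivity on 2, with alkylation at C5 or at the side-chain CH2 instead of C3. A second risk is transfer of the aminomethyl group from 4 to 2 by retro-Mannich reaction, which would lead to self-coupling of the pyranone. Fallback with the roles exchanged: from 2, aminomethylation with CH2(NMe2)2 gives 3-[(dimethylamino)methyl]-4-hydroxy-6-(2-oxopentyl)-2H-pyran-2-one F1, in which the position on the pyranone is fixed and can be purified. F1 (2.2 equiv) is then heated with 3 in 1,4-dioxane, whose two free ring carbons are both alkylated, and the route is rejoined at 6.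

**Step 7.** The most likely failure is incomplete capping together with thermal bridge exchange in the amine-containing medium, and consumption of the electrophile by self-reaction before both ends of 8 have reacted. Fallback with the roles exchanged: from 8, aminomethylation of the two free end-ring carbons with CH2(NMe2)2 gives 1-{2,4,6-trihydroxy-3,5-bis({3-butanoyl-5-[(dimethylamino)methyl]-2,4,6-trihydroxyphenyl}methyl)phenyl}butan-1-one F2. F2 is warmed with an excess of 9, a strongly acidic nucleophile with one reactive carbon that allows a lower temperature, and the route is rejoined at 12.

**Step 1.** The most likely failure is proton transfer from the more acidic product to unreacted dianion, which stops the acylation part-way, and a second acylation at the same carbon. Fallback through an aldol addition: from 1, the dianion is added to butanal to give racemic 4-hydroxy-6-(2-hydroxypentyl)-2H-pyran-2-one F3. Oxidation of the secondary alcohol of F3 with Dess–Martin periodinane in CH2Cl2 rejoins the route at 2.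

## Further compounds

F0 | step 4 | none | none
F1 | step 3 | 3-[(dimethylamino)methyl]-4-hydroxy-6-(2-oxopentyl)-2H-pyran-2-one | CCCC(=O)CC1=CC(O)=C(CN(C)C)C(=O)O1
F2 | step 7 | 1-{2,4,6-trihydroxy-3,5-bis({3-butanoyl-5-[(dimethylamino)methyl]-2,4,6-trihydroxyphenyl}methyl)phenyl}butan-1-one | CCCC(=O)c1c(O)c(Cc2c(O)c(CN(C)C)c(O)c(C(=O)CCC)c2O)c(O)c(Cc3c(O)c(CN(C)C)c(O)c(C(=O)CCC)c3O)c1O
F3 | step 1 | 4-hydroxy-6-(2-hydroxypentyl)-2H-pyran-2-one (racemic) | CCCC(O)CC1=CC(O)=CC(=O)O1
A1 | alternative 1 | 2-butanoyl-4-[(3-butanoyl-2,4,6-trihydroxyphenyl)methyl]-3,5-dihydroxy-6,6-dimethylcyclohexa-2,4-dien-1-one | CCCC(=O)C1=C(O)C(Cc2c(O)cc(O)c(C(=O)CCC)c2O)=C(O)C(C)(C)C1=O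
A2 | alternative 2 | all-aromatic pentamer of five methylene-bridged butyrylphloroglucinol rings, each end ring with one free carbon | CCCC(=O)c1c(O)cc(O)c(Cc2c(O)c(Cc3c(O)c(Cc4c(O)c(Cc5c(O)cc(O)c(C(=O)CCC)c5O)c(O)c(C(=O)CCC)c4O)c(O)c(C(=O)CCC)c3O)c(O)c(C(=O)CCC)c2O)c1O
A3 | alternative 3 | acyl-free pentamer: two filicinic acid end rings and three phloroglucinol rings joined by four CH2 bridges | O=C1C=C(O)C(Cc2c(O)c(Cc3c(O)c(Cc4c(O)c(CC5=C(O)C(C)(C)C(=O)C=C5O)c(O)cc4O)c(O)cc3O)c(O)cc2O)=C(O)C1(C)C
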